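A closed flask (teal) and a tank (ochre) both hold the same charge for 2.0 h, the tank on average, so I compared how they share it out. I followed the odds, ring divided by open dimer.

| setting | Sunday's | Saturday's | Thursday's | amber | teal | ochre |
|---|---|---|---|---|---|---|
| substrate | 0.050 M | 0.025 M | 0.038 M | 0.050 M | 0.050 M | 0.050 M |
| remark | run made earlier | run made earlier | run made earlier | a tube with plug flow, the mixed feed as stated, residence time 2.0 h | a closed flask charged with all of it at once and left for 2.0 h | a single well-mixed tank run continuously and read at steady state, 2.0 h in it on average |
| time |  |  |  | 2.0 h | 2.0 h |  |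

| run | time / min | ring / % | open dimer / % | substrate / % |
|---|---|---|---|---|
| Sunday's | 20.0 | 48 | 28 | 17 |
| Sunday's | 40.0 | 45 | 30 | 8 |
| Sunday's | 50.0 | 45 | 33 | 9 |
| Sunday's | 80.0 | 41 | 37 | 8 |
| Saturday's | 30.0 | 58 | 21 | 15 |
| Saturday's | 60.0 | 52 | 24 | 12 |
| Saturday's | 90.0 | 47 | 24 | 10 |
| Saturday's | 120 | 43 | 29 | 9 |
| Thursday's | 10.0 | 42 | 25 | 28 |
| Thursday's | 20.0 | 50 | 29 | 19 |
| Thursday's | 50.0 | 44 | 29 | 12 |
| Thursday's | 120 | 41 | 34 | 6 |

(readings scatter by 2 percentage points)

1. the set-up with the highest share of ring in all that became ring or open dimer, at the outlet or at the end ("none" if the first two lie within 2 percentage points) (amber / teal / ochre / none)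
2. share of ring in all that became ring or open dimer, at the outlet or at the end, amber
3. share of ring in all that became ring or open dimer, at the outlet or at the end, teal
4. share of ring in all that became ring or open dimer, at the outlet or at the end, ochre

- in percentages every species weighs as the substrate in it: one open dimer or idle adduct counts as two
- for ring the idle adduct is counted in
- the stated concentrations are those of everything mixed, before any reaction; amounts are the same in each set-up
- on the list of suspects stand: substrate <-> ring; 2 substrate -> open dimer; substrate <-> dormant form; substrate + ring <-> idle adduct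
- the earlier runs were made in a closed, stirred flask
- in an amount of ring, one idle adduct counts as one ring

Sunday's run has the charge asked about, and its odds read 1.71 at 20.0 min and 1.11 at 80.0 min. Those two readings, with their scatter, give 317 min, the decade time T10, the time in which a closed flask's odds fall tenfold. Carried on to 2.0 h, it gave me odds of 0.828, a share of 45.3% for teal. I expected the same for amber, since a plug in a tube ages as the flask does. I had no such clock for the tank.

The forecast was higher than mine, at 51% for both teal and amber. It put ochre first at 63%, with the ground “Low substrate favours ring”.

The flask gave 48.6% for teal and amber and 63.8% for ochre, so ochre leads as forecast. Teal's odds are 0.945. Ochre's odds are 1.76, about what Sunday's closed flask read at 20.0 min.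

    substrate ⇌ ring (K = 3.80, k = 0.00160 s⁻¹)
    2 substrate → open dimer (k = 0.0160 L mol⁻¹ s⁻¹)
    substrate ⇌ dormant form (K = 5.60, k = 1.80 × 10⁻⁴ s⁻¹)
    substrate + ring ⇌ idle adduct, settled at all times (K = 6.90 L mol⁻¹)

Substrate's half-life by the forward step to ring alone is 0.12 h, far shorter than the 2.0 h of teal, which holds 16.7 such half-lives. By the forward step to dormant form alone it is 1.1 h, so the same time holds 1.87 of them. Left for 20.0 h, teal's share is 17.2%, which is odds of 0.208. Carried on from 2.0 h to 20.0 h, my T10 of 317 min gives a fall by a factor of 2580, but teal's odds fell by a factor of 4.55, far less.

The earlier runs and the new flask stem from a simulated flask with made-up constants.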